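Target: lactucaxanthin, (all-E,3R,6R,3'R,6'R)-ε,ε-carotene-3,3'-diol, C40H56O2. It is C2-symmetric, and in each ring the OH is trans to the polyene chain.

## Retrosynthetic overview
1. The C40 diol is cut at C11=C12 and C11'=C12' by a double Wittig. This gives two identical C15 phosphonium salts and the C10 trienedial.
2. The C15 salt comes from the vinyl carbinol, which comes from (3R,6R)-3-hydroxy-α-ionone and a vinyl Grignard reagent.
3. The C3 hydroxyl comes from direct C3–H hydroxylation of (R)-α-ionone, trans to the chain, as the plant ε-ring hydroxylase does.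
4. The ring comes from acyclic pseudoionone by a catalytic enantioselective proton-initiated cyclisation. H+ adds at C2, the C1–C6 bond forms and H-4 is lost, which is the lycopene ε-cyclase sequence. This step sets C6.
5. Ring order: step 1 is the only ring-forming event. Both cyclohexene rings of the target come from that one operation, before oxidation and chain building.

Assumption: positions follow carotenoid numbering (C1 gem-dimethyl carbon, C3 carbinol, C5 methyl-bearing alkene carbon, C6 chain-bearing carbon); commercial pseudoionone is 3E with a 5E/5Z mixture and is drawn as 5E; which antipode of the step 1 catalyst gives R must be found in one test run, and both antipodes are equally accessible.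

## Route

Step 1
Reactants: 1 pseudoionone [(3E,5E)-6,10-dimethylundeca-3,5,9-trien-2-one]
Product: 3 (R)-α-ionone [(3E)-4-((1R)-2,6,6-trimethylcyclohex-2-en-1-yl)but-3-en-2-one], via tertiary cyclohexyl cation 2 (not isolated)
Conditions: confined chiral BINOL-derived imidodiphosphorimidate Brønsted acid (IDPi, N-triflyl core, bulky 3,3'-aryl groups, 5 mol %), (CF3)3COH/CH2Cl2, −20 °C, stopped at about 90 % conversion
Reagents that add atoms: none
Why: Proposed new method: the strongly acidic confined acid protonates the isolated trisubstituted alkene at C2 while the dienone carbonyl is hydrogen-bonded in the chiral pocket, the C5=C6 alkene closes the C1–C6 bond on one enantiotopic face through a chair-like transition state with the enone arm equatorial (setting C6 as R), and the paired chiral anion removes the neighbouring H-4 to give the kinetic ε-type alkene rather than β-ionone; the 5E and 5Z isomers should converge because the hydrogen-bonded dienone rotates about C5=C6 faster than it cyclises, and the closest known reactions are the racemic H3PO4 cation–olefin cyclisation of pseudoionone to α-ionone and IDPi-catalysed proton-initiated polyene cyclisation in fluorinated alcohols.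

Step 2
Reactants: 3 (R)-α-ionone
Product: 4 (3R,6R)-3-hydroxy-α-ionone [(3E)-4-((1R,4R)-4-hydroxy-2,6,6-trimethylcyclohex-2-en-1-yl)but-3-en-2-one; OH trans to the side chain]
Conditions: E. coli cells expressing a cytochrome P450 (the one from a screening panel that gives the trans alcohol 4) with its ferredoxin and reductase, air, NADH recycled with D-glucose/glucose dehydrogenase, phosphate buffer pH 7.4, 2 % EtOH, 30 °C; EtOAc extraction
Reagents that add atoms: dioxygen, O=O
Why: Enzymatic allylic C–H hydroxylation (P450 hydrogen abstraction and oxygen rebound) of α-ionone is known to go to the unhindered allylic CH2 at C3, and the enzyme is chosen to deliver oxygen on the ring face opposite the C6 chain from either enantiomer, so (6R)-3 gives the 3,6-trans alcohol, which is 3R.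

Step 3
Reactants: 4 (3R,6R)-3-hydroxy-α-ionone; 5 vinylmagnesium bromide
Product: 6 (1R,4R)-4-((1E)-3-hydroxy-3-methylpenta-1,4-dien-1-yl)-3,5,5-trimethylcyclohex-2-en-1-ol (both C9 epimers)
Conditions: CH2=CHMgBr (2.5 equiv), THF, −30 → 0 °C; sat. aq NH4Cl; used crude
Reagents that add atoms: none
Why: Grignard 1,2-addition to the enone carbonyl (the vinyl-ionol reaction of retinoid manufacture): the first equivalent only deprotonates the C3 OH, the second adds to C9, the low temperature avoids γ-deprotonation at C6, and the new C9 centre does not matter because it becomes sp2 in step 4.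

Step 4
Reactants: 6 vinyl carbinol diol
Product: 8 ((2E,4E)-5-((1R,4R)-4-hydroxy-2,6,6-trimethylcyclohex-2-en-1-yl)-3-methylpenta-2,4-dien-1-yl)triphenylphosphonium bromide, via pentadienyl cation 7 (not isolated)
Conditions: Ph3P·HBr (1.0 equiv), CH2Cl2, 0 °C → rt; precipitated and recrystallised from CH2Cl2/EtOAc
Reagents that add atoms: triphenylphosphine hydrobromide, [Br-].c1ccc(cc1)[PH+](c1ccccc1)c1ccccc1
Why: Allylic SN1'-type phosphonium salt formation from a vinyl carbinol: the tertiary, doubly allylic C9 alcohol ionises far faster than the secondary ring allylic alcohol under the weak acid Ph3PH+, PPh3 captures the cation at its unhindered primary end C11 to give the conjugated 7E,9E salt, and one equivalent of acid in a non-nucleophilic solvent leaves C3 and C6 untouched.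

Step 5
Reactants: 8 C15 phosphonium bromide (2 equiv); 9 (2E,4E,6E)-2,7-dimethylocta-2,4,6-trienedial (1 equiv)
Product: 13 lactucaxanthin [(all-E,3R,6R,3'R,6'R)-ε,ε-carotene-3,3'-diol], via C15 phosphorane 10 (not isolated), via C25 apo-aldehyde 11 (not isolated), via 11Z-containing diol mixture 12 (not isolated)
Conditions: NaOMe (2.2 equiv), MeOH/CH2Cl2, −10 °C → rt, N2, dark; solvent changed to EtOH, reflux 3 h (Z → E), crystallised on cooling
Reagents that add atoms: none
Why: Two-fold Wittig olefination of the symmetrical dialdehyde (the C15 + C10 + C15 carotenoid coupling) tolerates free hydroxyl groups, the 11Z bonds formed beside E relax thermally to the all-E polyene that crystallises, no stereocentre is touched, and the pairwise union sends most of any minor enantiomer of 8 into a removable meso diastereomer.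

## Compound list
1 | pseudoionone, (3E,5E)-6,10-dimethylundeca-3,5,9-trien-2-one | CC(C)=CCC/C(C)=C/C=C/C(C)=O | starting material
2 | tertiary C5 cyclohexyl cation, paired with the chiral anion, C6 configured as in 3 | C[C+]1CCCC(C)(C)[C@H]1/C=C/C(C)=O | intermediate
3 | (R)-α-ionone | CC1=CCCC(C)(C)[C@H]1/C=C/C(C)=O | intermediate
4 | (3R,6R)-3-hydroxy-α-ionone (trans) | CC1=C[C@H](O)CC(C)(C)[C@H]1/C=C/C(C)=O | intermediate
5 | vinylmagnesium bromide | C=C[Mg]Br | starting material
6 | (3R,6R)-3-hydroxy-vinyl-α-ionol, C9 epimers | CC1=C[C@H](O)CC(C)(C)[C@H]1/C=C/C(C)(O)C=C | intermediate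
7 | C7–C11 pentadienyl cation | CC1=C[C@H](O)CC(C)(C)[C@H]1/C=C/[C+](C)C=C | intermediate
8 | C15 (3R,6R)-3-hydroxy-ε-end triphenylphosphonium bromide, 7E,9E | CC1=C[C@H](O)CC(C)(C)[C@H]1/C=C/C(C)=C/C[P+](c1ccccc1)(c1ccccc1)c1ccccc1.[Br-] | intermediate
9 | (2E,4E,6E)-2,7-dimethylocta-2,4,6-trienedial | O=C/C(C)=C/C=C/C=C(C)/C=O | starting material
10 | C15 phosphorane (ylide of 8) | CC1=C[C@H](O)CC(C)(C)[C@H]1/C=C/C(C)=C/C=P(c1ccccc1)(c1ccccc1)c1ccccc1 | intermediate
11 | (3R,6R)-3-hydroxy-12'-apo-ε-caroten-12'-al, 11E/Z | CC1=C[C@H](O)CC(C)(C)[C@H]1/C=C/C(C)=C/C=CC(/C)=C/C=C/C=C(C)/C=O | intermediate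
12 | (3R,6R,3'R,6'R)-ε,ε-carotene-3,3'-diol, E/Z mixture at C11=C12 and C11'=C12' | CC1=C[C@H](O)CC(C)(C)[C@H]1/C=C/C(C)=C/C=CC(/C)=C/C=C/C=C(\C)C=C/C=C(C)/C=C/[C@H]1C(C)=C[C@H](O)CC1(C)C | intermediate
13 | lactucaxanthin, all-E | CC1=C[C@H](O)CC(C)(C)[C@H]1/C=C/C(C)=C/C=C/C(C)=C/C=C/C=C(C)/C=C/C=C(C)/C=C/[C@H]1C(C)=C[C@H](O)CC1(C)C | target

## Count and risks
Total steps: 5. Longest linear sequence: 5 (1 → 3 → 4 → 6 → 8 → 13).

**Most likely to fail, first: step 1.**
- The nucleophilic alkene is part of a deactivated dienone.
- The level and sense of induction are unknown.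
- The acid can take 3 on to achiral β-ionone.
- About 90 % ee would be enough because of the amplification in step 5.

Fallback, from 1 back to 4: the ring is closed without asymmetric induction and the halves are resolved as diastereomers. Compound 1 is cyclised with 85 % H3PO4 to racemic α-ionone F1. The hydroxylase of step 2, screened to take both enantiomers to the trans alcohols, converts it to racemic trans-3-hydroxy-α-ionone F2. Esterification with (1S,4R)-camphanoyl chloride in pyridine, followed by crystallisation and chromatography, gives the (3R,6R)-camphanate F3 and the (3S,6S)-camphanate F4. Methanolysis of F3 (K2CO3, MeOH, 0 °C) gives 4.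

**Second: step 2.**
- Substrate loading is low.
- Some over-oxidation to the 3-ketone occurs.
- The enzyme has to be expressed in house.

Fallback, from 3 (with 5) back to 6: the C–H hydroxylation is replaced by chemical oxidation to the enone and hydride reduction, done after the side-chain ketone is gone. Compound 3 and CH2=CHMgBr give (6R)-vinyl-α-ionol F5. Radical allylic oxidation (t-BuOOH, Rh2(cap)4, that is dirhodium tetracaprolactamate, K2CO3, CH2Cl2) gives the (6R)-3-oxo-vinyl-α-ionol F6, in which the ring ketone is the only carbonyl. KBH(s-Bu)3 in THF at −78 °C should attack away from the axial C1 methyl group and so place the OH trans to the chain, giving 6. Any cis epimer is removed by chromatography.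

**Third: step 4.**
- The ring allylic alcohol may also ionise, which would lead to C3 epimerisation, dehydration or a second phosphonium group.

Fallback, from 4 and 9 back to 12: the polarity of the coupling is reversed, so no acid ever meets the ring alcohol.
- Ring half: Horner–Wadsworth–Emmons reaction of 4 with diethyl cyanomethylphosphonate and NaH gives the C15 hydroxy nitrile F7. i-Bu2AlH followed by buffered hydrolysis gives the C15 hydroxy aldehyde F8.
- Central unit: 9 is reduced with NaBH4 to the C10 trienediol F9, which Ph3P·HBr converts to the C10 bis(triphenylphosphonium) dibromide F10.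
- Coupling: F10 with NaOMe and two equivalents of F8 gives 12, which is isomerised and crystallised as in step 5.

## Further compounds
F1 | step 1 | racemic α-ionone | CC1=CCCC(C)(C)C1/C=C/C(C)=O
F2 | step 1 | racemic trans-3-hydroxy-α-ionone | CC1=C[C@H](O)CC(C)(C)[C@H]1/C=C/C(C)=O.CC1=C[C@@H](O)CC(C)(C)[C@@H]1/C=C/C(C)=O
F3 | step 1 | (3R,6R)-3-hydroxy-α-ionone (1S,4R)-camphanate | CC1(C)[C@@]2(C)CC[C@@]1(OC2=O)C(=O)O[C@H]3C=C(C)[C@H](/C=C/C(C)=O)C(C)(C)C3
F4 | step 1 | (3S,6S)-3-hydroxy-α-ionone (1S,4R)-camphanate | CC1(C)[C@@]2(C)CC[C@@]1(OC2=O)C(=O)O[C@@H]3C=C(C)[C@@H](/C=C/C(C)=O)C(C)(C)C3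
F5 | step 2 | (6R)-vinyl-α-ionol, C9 epimers | CC1=CCCC(C)(C)[C@H]1/C=C/C(C)(O)C=C
F6 | step 2 | (6R)-3-oxo-vinyl-α-ionol, C9 epimers | CC1=CC(=O)CC(C)(C)[C@H]1/C=C/C(C)(O)C=C
F7 | step 4 | (2E,4E)-5-((1R,4R)-4-hydroxy-2,6,6-trimethylcyclohex-2-en-1-yl)-3-methylpenta-2,4-dienenitrile | CC1=C[C@H](O)CC(C)(C)[C@H]1/C=C/C(C)=C/C#N
F8 | step 4 | (2E,4E)-5-((1R,4R)-4-hydroxy-2,6,6-trimethylcyclohex-2-en-1-yl)-3-methylpenta-2,4-dienal | CC1=C[C@H](O)CC(C)(C)[C@H]1/C=C/C(C)=C/C=O
F9 | step 4 | (2E,4E,6E)-2,7-dimethylocta-2,4,6-triene-1,8-diol | OC/C(C)=C/C=C/C=C(C)/CO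
F10 | step 4 | (2E,4E,6E)-2,7-dimethylocta-2,4,6-triene-1,8-diylbis(triphenylphosphonium) dibromide | c1ccccc1[P+](c1ccccc1)(c1ccccc1)C/C(C)=C/C=C/C=C(C)/C[P+](c1ccccc1)(c1ccccc1)c1ccccc1.[Br-].[Br-]
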